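Readings and results were generated by integration from invented constants; the scatter is artificial.

Intermediate cannot take up the whole substrate charge in this flask, although partner stands at twice the substrate, since partner also decomposes by itself.

| flask | substrate | partner | remark | time |
|---|---|---|---|---|
| north | 0.010 M | 0.028 M | run made earlier |  |
| south-east | 0.010 M | 0.044 M | run made earlier |  |
| south-west | 0.020 M | 0.020 M | run made earlier |  |
| flask | 0.010 M | 0.0200 M |  | 15 d |

| run | time / d | intermediate / % | product / % |
|---|---|---|---|
| north | 0.417 | 66 | 0 |
| north | 0.833 | 76 | 2 |
| north | 1.67 | 86 | 5 |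
| north | 2.50 | 82 | 9 |
| north | 5.00 | 73 | 20 |
| north | 10.0 | 57 | 33 |
| south-east | 0.417 | 81 | 1 |
| south-east | 0.833 | 87 | 5 |
| south-east | 1.67 | 92 | 9 |
| south-east | 2.50 | 89 | 11 |
| south-east | 5.00 | 76 | 17 |
| south-east | 10.0 | 58 | 36 |
| south-west | 0.417 | 45 | 4 |
| south-west | 1.04 | 56 | 3 |
| south-west | 2.08 | 56 | 6 |
| south-west | 4.00 | 48 | 9 |
| south-west | 10.0 | 38 | 23 |

(scatter of a reading: 2 percentage points)

- for product the crystals are counted in
- as a solid, counted per litre of solution: crystals
- the earlier runs were read with a standard deviation of 2 percentage points
- steps thought possible: substrate + partner -> intermediate; intermediate <-> product; crystals <-> product; partner -> decomposed reagent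

- the moment within 15 d at which there is most intermediate
- the amount of intermediate, in percent of the substrate charged, at that time

How much partner does decomposition take? Coupling costs one equivalent of partner per fraction coupled. Partner lost to decomposition, in equivalents, equals the crossover level, as a fraction of the substrate charge, times ln(charge/substrate left). The south-west run, with equal charges, holds 61.0% of its substrate as intermediate plus product at 10.0 d. That reading gives 0.00828 M, the substrate level at which both steps take partner equally: the crossover level. In this flask it is 82.8% of the charge.

How far does this flask couple? Leaving 25.0% of the substrate costs 1.90 equivalents and leaving 20.0% costs 2.13, against 2.00 charged.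

How much of that is lost to product? In the north run's highest intermediate reading, at 1.67 d, product is 5.49% of what had formed. This correction puts the peak between 70.9% and 75.6%.

The forecast gives 72% (range 67% to 77%) at 1.8 d (range 1.2 d to 2.6 d), on the ground that “the partner decomposes while it reacts”.

The flask peaks at 1.76 d with 70.8%, inside both forecast ranges.

    substrate + partner → intermediate (k = 0.0980 L mol⁻¹ min⁻¹)
    intermediate ⇌ product (K = 1.20, k = 3.80 × 10⁻⁵ min⁻¹)
    crystals ⇌ product, rate k3*(cs3 - [product]) while solid is left; crystals form when [product] > cs3 (solubility = 0.610 mM, k = 0.00300 min⁻¹)
    partner → decomposed reagent (k = 7.70 × 10⁻⁴ min⁻¹)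

Partner, the limiting reagent, stands at 0% at 15.0 d, with 21% of the substrate left in the flask, a rest that the crossover level prices at 2.08 equivalents. A neighbour charged with 0.025 M of substrate holds 0.800 equivalents of partner. Its simulated rest of 45.1% is priced at 0.813 equivalents, and its intermediate peaks at 51.1%.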